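The data stem from a simulated flask with made-up constants, and the scatter is random.

If a catalyst in its round had even odds at each pass of giving a Zc or being lost, it would give one Zc on average, and in this flask that zero of the scale lies at 8.60% of the Za charged. Za takes Zb into Zf, Zf turns into Zg, and Zg gives Zc and returns Zb. Zf can also meet Ze and leave the round as Zj, while Zd carries Za off to Zh.

common to all: Za 0.10 M; Zb 8.6 mM; temperature 20 °C

|  | Zd | Ze | remark | time |
|---|---|---|---|---|
| elm | 0.010 M | 0.030 M | the very flask that is asked about, followed so far |  |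
| flask | 0.0100 M | 0.0300 M |  | 25 h |

elm run (percent of the Za charged)

| time / h | Zc / % | Za / % |
|---|---|---|
| 0.833 | 0.4 | 92.4 |
| 2.50 | 4.2 | 84.4 |
| 4.00 | 6.6 | 79.3 |
| 6.00 | 9.5 | 75.9 |
| 10.0 | 12.3 | 70.8 |
| 12.0 | 12.2 | 69.3 |
| 15.0 | 14.1 | 67.2 |

(each reading ± 0.5 percentage points)

- epsilon: at 25 h take out 90% of the Zc then present, then wait 12 h
- delta: change nothing and wait 12 h more
- gamma: at 25 h add Zb, 100% of the amount charged, then wait 12 h
- zeta: at 25 h raise the temperature by 25 K, then wait 12 h

- Zc that was removed still counts
- steps thought possible: Za + Zd -> Zh; Zf <-> Zg; Za + Zb -> Zf; Zf + Ze -> Zj; Zg -> Zb + Zc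
- the earlier runs do not show what temperature does; that part of a forecast is a guess
- additions bring no volume worth counting

- Zc, in percent of the Za first charged, at 25 h
- which option adds most Zc ("none" when 2 percentage points or less is all one gets) (epsilon / delta / gamma / zeta / none)
- Zc present, with what was taken out counted in, in percent of the Za first charged, after epsilon
- Zc present, with what was taken out counted in, in percent of the Za first charged, after gamma

I began with the last reading. At 15.0 h Zc stood at 14.1%, or 1.64 Zc per Zb charged, already above the even-odds mark. The hourly rise between 2.50 h and 6.00 h was 2.96 times the rise between 6.00 h and 15.0 h, yet Za still stood at 67.2%. I therefore read the slowing as catalyst being lost, with a decay constant of 0.174 h⁻¹. Carried to 25 h, that adds 1.1 percentage points and gives 15.2%.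

The weak link was the constant decay, since a capture that needs Za and then Ze should slow as both fall. I scaled the constant by the fall in Za between 6.00 h and 15.0 h, and by the 71.3% of Ze that remains once each catalyst has taken one. That gave a gentler 0.110 h⁻¹. The tail grew to 1.9 points, so I committed to 16.0%. That is 1.86 Zc per Zb charged, and this count of Zc per catalyst charged, the turnover number, is what I carried.

Waiting adds a further 0.69 points. Zc enters no listed step as a reagent, so I expected epsilon to match waiting, at 16.7%. Heat is a guess. A fresh charge should repeat about what the first charge had made by 12.0 h, so gamma should reach 28.2%.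

The forecast gave 15.4%, below mine, with gamma best, 15.7% after epsilon and 29.5% after gamma: “Fresh Zb is the real lever”.

The flask gives 16.1%, with gamma best, 16.7% after epsilon and 30.6% after gamma.

    Za + Zd → Zh (k = 0.100 L mol⁻¹ min⁻¹, Ea = 67.0 kJ mol⁻¹)
    Zf ⇌ Zg (K = 0.210, k = 1.00 min⁻¹, Ea = 73.0 kJ mol⁻¹, ΔH = −34.0 kJ mol⁻¹)
    Za + Zb → Zf (k = 0.110 L mol⁻¹ min⁻¹, Ea = 50.0 kJ mol⁻¹)
    Zf + Ze → Zj (k = 0.490 L mol⁻¹ min⁻¹, Ea = 45.0 kJ mol⁻¹)
    Zg → Zb + Zc (k = 0.120 min⁻¹, Ea = 77.0 kJ mol⁻¹)
    (constants at 20 °C)

The result is 1.87 Zc per Zb, against my 1.86, and gamma raised Zc by 1.68 per Zb added in 12 h. In this flask at 25.0 h, 95.7% of the catalyst sits in Zj while 65.6% of the Za is free. Part of the reason for so small a count shows in two runs of this flask, which act together: against 16.1% of Zc at 25 h, removing the step from Zf and Ze to Zj gives 59.1%, and removing the return of Zg to Zf gives 63.7%.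

In a neighbouring flask charged with 0.17 M of Za, its other charges and the time held, my count gives 9.41% of its Za. The computed result is 9.89%.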